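## Retrosynthetic overview
1. Target ⇒ (HCl) 11,13-spiro-epoxide carrying a 5-O-TES group ⇒ (angelic acid) 8β,9β-diol ⇒ (OsO4) bridged (Z)-8,9-alkene.
2. Ten-membered carbocycle (last ring formed) ⇒ ring-closing metathesis of a C-7/C-10 divinyl compound.
3. Furanone ring and quaternary C-10 ⇒ gold-catalysed heterocyclisation with a 1,2-vinyl shift (C-1→C-10) of an acyclic tertiary α-ketol. This is the key step.
4. C-4–C-5 ⇒ iridium-catalysed anti-propargylation that joins a west enyne ketol (lactamide + vinylacetylene + vinyl Grignard) to an east spiro-epoxy lactone alcohol (hydroxymethylbutenolide + vinyl Grignard + iminium salt).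
5. Ring order: butyrolactone (purchased) → oxirane → furanone → carbocycle.

Numbering note: C-1 ketone, C-2=C-3 enol ether, C-4 (Me-15), C-5 (OH), C-6 (lactone O), C-7, C-8 (O-angeloyl), C-9 (OH), C-10 (Me-14, ether O), C-11 (OH), C-12 (lactone C=O), C-13 (CH2Cl).

Assumption: but-1-en-3-yne is bought as a stabilised solution, and the ligand in step 8 is used as the enantiomer that gives the (4S,5S) adduct.

## Route

Step 1
Reactants: 1 (S)-2-hydroxy-N,N-dimethylpropanamide; 2 but-1-en-3-yne
Product: 4 (2S)-2-hydroxyhept-6-en-4-yn-3-one, via lithium but-1-en-3-yn-1-ide 3 (not isolated)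
Conditions: 2 (2.2 equiv), n-BuLi (2.1 equiv), THF, −78 °C; then 1, −78 to −20 °C; aq. NH4Cl
Reagents that add atoms: none
Why: Acylation of a lithium acetylide by a tertiary amide stops at the alkoxide-chelated tetrahedral adduct, so the ynone appears only on quench and the lactate stereocentre is untouched.

Step 2
Reactants: 4 (2S)-2-hydroxyhept-6-en-4-yn-3-one; 5 vinylmagnesium bromide
Product: 6 (2S,3R)-3-ethenylhept-6-en-4-yne-2,3-diol
Conditions: 5 (3 equiv), THF, −78 °C; aq. NH4Cl
Reagents that add atoms: none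
Why: In this Cram-chelate 1,2-addition the magnesium alkoxide ties the carbinol oxygen to the ketone oxygen and the Grignard reagent attacks from the face carrying H rather than CH3, which sets the tertiary carbinol (future C-1) as R.

Step 3
Reactants: 6 (2S,3R)-3-ethenylhept-6-en-4-yne-2,3-diol
Product: 7 (3R)-3-ethenyl-3-hydroxyhept-6-en-4-yn-2-one
Conditions: IBX (1.5 equiv), DMSO, rt
Reagents that add atoms: none
Why: IBX oxidation converts the only secondary alcohol of the secondary/tertiary 1,2-diol into the α-ketol without glycol cleavage and leaves the tertiary centre intact.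

Step 4
Reactants: 8 (S)-5-(hydroxymethyl)furan-2(5H)-one
Product: 9 (5S)-5-[(triethylsilyloxy)methyl]furan-2(5H)-one
Conditions: TESCl, imidazole, CH2Cl2, 0 °C
Reagents that add atoms: chlorotriethylsilane (TESCl), CC[Si](Cl)(CC)CC
Why: Standard silylation masks the primary alcohol and enlarges the C-6 substituent that steers the next step.

Step 5
Reactants: 9 (5S)-5-[(triethylsilyloxy)methyl]furan-2(5H)-one; 5 vinylmagnesium bromide; 10 N,N-dimethylmethyleneiminium iodide
Product: 13 (3R,4S,5S)-3-[(dimethylamino)methyl]-4-ethenyl-5-(hydroxymethyl)oxolan-2-one, via ketene silyl acetal 11 (not isolated), via Mannich base silyl ether 12 (not isolated)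
Conditions: 5 (1.5 equiv), CuBr·SMe2 (10 mol %), TMSCl (2 equiv), THF, −78 °C; then 10, CH2Cl2, −78 °C to rt; 1 M HCl, THF, rt; NaHCO3
Reagents that add atoms: none
Why: The copper-catalysed, TMSCl-accelerated conjugate addition enters anti to the C-6 side chain (sets C-7, trans), the ketene silyl acetal then undergoes Mannich aminomethylation (brings C-13), and the acid work-up removes the TES group.

Step 6
Reactants: 13 (3R,4S,5S)-3-[(dimethylamino)methyl]-4-ethenyl-5-(hydroxymethyl)oxolan-2-one
Product: 15 (4S,5S)-4-ethenyl-5-(hydroxymethyl)-3-methylideneoxolan-2-one, via trimethylammonium iodide 14 (not isolated)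
Conditions: MeI, MeOH, rt; then aq. NaHCO3, CH2Cl2, rt
Reagents that add atoms: none
Why: Exhaustive N-methylation followed by Hofmann-type E1cB elimination is the classical α-methylenation of lactones and does not touch C-6 or C-7.

Step 7
Reactants: 15 (4S,5S)-4-ethenyl-5-(hydroxymethyl)-3-methylideneoxolan-2-one
Product: 16 (3R,6S,7R)-7-ethenyl-6-(hydroxymethyl)-1,5-dioxaspiro[2.4]heptan-4-one
Conditions: t-BuOOH (decane), DBU (0.5 equiv), CH2Cl2, 0 °C to rt
Reagents that add atoms: tert-butyl hydroperoxide, CC(C)(C)OO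
Why: In this Weitz–Scheffer nucleophilic epoxidation the peroxide anion adds only to the electron-poor exocyclic methylene, and the enolate closes onto oxygen on the face anti to the C-7 vinyl group, which fixes the C-11–O configuration and removes the enolisable lactone position.

Step 8
Reactants: 16 (3R,6S,7R)-7-ethenyl-6-(hydroxymethyl)-1,5-dioxaspiro[2.4]heptan-4-one; 7 (3R)-3-ethenyl-3-hydroxyhept-6-en-4-yn-2-one
Product: 17 (3R,6S,7R)-7-ethenyl-6-[(1S,2S,5R)-5-ethenyl-1,5-dihydroxy-2-methyl-6-oxohept-3-yn-1-yl]-1,5-dioxaspiro[2.4]heptan-4-one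
Conditions: [Ir(cod)Cl]2 (5 mol %), SEGPHOS (10 mol %) of the required handedness, K2CO3 (10 mol %), THF, 70 °C, sealed tube
Reagents that add atoms: none
Why: In this iridium-catalysed transfer-hydrogenative carbonyl (α-methyl)propargylation the catalyst dehydrogenates the primary alcohol, the iridium hydride adds only to the conjugated vinyl terminus of 7, and the allenyl/propargyl-iridium species adds to the transient aldehyde through a closed chair transition state, giving the 4,5-anti adduct with ligand-controlled faces (sets C-4 and C-5).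

Step 9
Reactants: 17 homopropargylic alcohol
Product: 18 5-O-triethylsilyl ether of 17
Conditions: TESCl, imidazole, CH2Cl2, 0 °C to rt
Reagents that add atoms: chlorotriethylsilane (TESCl), CC[Si](Cl)(CC)CC
Why: Silylation takes the secondary C-5 hydroxyl only, because the tertiary propargylic carbinol is too hindered, and this blocks 5-endo hydroalkoxylation in step 10 and acylation at O-5 in step 13.

Step 10
Reactants: 18 5-O-triethylsilyl α-ketol
Product: 19 (3R,6S,7R)-7-ethenyl-6-{(1S,2R)-2-[(5S)-5-ethenyl-5-methyl-4-oxo-4,5-dihydrofuran-2-yl]-1-(triethylsilyloxy)propyl}-1,5-dioxaspiro[2.4]heptan-4-one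
Conditions: Ph3PAuNTf2 (5 mol %), 4 Å MS, CH2Cl2, 0 °C to rt
Reagents that add atoms: none
Why: Proposed new method: cationic monovalent gold activates the C-2≡C-3 alkyne and the acetyl oxygen closes 5-endo-dig on C-3 to give a cyclic oxocarbenium vinyl-gold species in which C-2 is locked syn-periplanar to the C-10=O+ bond; the vinyl group on C-1 therefore stands perpendicular to the cation and shifts suprafacially from C-1 to C-10 through a bridged cyclopropylcarbinyl-like transition state while the C-1 hydroxyl collapses to the ketone (semipinacol/α-ketol step), and protodeauration frees the catalyst, so the (1R) carbinol is copied into the (10S) quaternary centre; the closest known reaction type is the platinum- or gold-catalysed heterocyclisation/1,2-alkyl migration of 2-hydroxy-2-alkynyl ketones, which has not been shown for an alkenyl migrating group, for chirality transfer from an acyclic enantioenriched carbinol, or beside a competing 1,4-enyne.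

Step 11
Reactants: 19 divinyl furanone
Product: 20 bridged (8Z)-cycloalkene (3,10-epoxygermacra-2,8-dien-1-one 6,12-olide carrying the 11,13-spiro-epoxide and 5-OTES)
Conditions: second-generation Hoveyda–Grubbs catalyst (15 mol %), toluene (1 mM), 80 °C, argon sparge
Reagents that add atoms: none
Why: In this ring-closing olefin metathesis the trans-lactone and the flat furanone pre-organise the two vinyl groups, loss of ethene drives the closure, and only the Z alkene fits the bridged nine-membered oxacycle.

Step 12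
Reactants: 20 bridged (8Z)-cycloalkene
Product: 21 8β,9β-diol (8S,9S)
Conditions: OsO4 (5 mol %), NMO (1.5 equiv), acetone–H2O, 0 °C to rt
Reagents that add atoms: N-methylmorpholine N-oxide, C[N+]1([O-])CCOCC1; water, O
Why: In this Upjohn syn-dihydroxylation, with H-7 eclipsing the cis-alkene (allylic 1,3-strain) and Me-14 anti to C-8, one face is flanked only by the bridging ether oxygen and C-6 while the other is shielded by quaternary C-11 and the C-1 carbonyl, so osmylation gives the 8,9-erythro diol of the target, and the electron-poor furanone alkene is spared.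

Step 13
Reactants: 21 8β,9β-diol; 22 angelic acid
Product: 24 8-O-angelate, via angelic trichlorobenzoic anhydride 23 (not isolated)
Conditions: 22, 2,4,6-trichlorobenzoyl chloride, Et3N, toluene, rt; then 21, toluene, 75 °C (no DMAP)
Reagents that add atoms: none
Why: Yamaguchi-type mixed-anhydride esterification without a nucleophilic catalyst keeps the Z geometry of the angelate, and it acylates O-8 because the C-9 hydroxyl is neopentylic (next to quaternary C-10) and hydrogen-bonded.

Step 14
Reactants: 24 8-O-angelate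
Product: 25 target CNP0340393.2
Conditions: HCl (4 M in 1,4-dioxane, 5 equiv), THF–H2O (20:1), 0 °C
Reagents that add atoms: hydrogen chloride, Cl
Why: Acid-promoted SN2 opening of the α-carbonyl spiro-epoxide by chloride occurs at the unhindered CH2 (C-13), so the C-11–O bond and its configuration are retained, and the same acid cleaves the TES ether.

## Compound list
1 | (S)-2-hydroxy-N,N-dimethylpropanamide | C[C@H](O)C(=O)N(C)C | starting material
2 | but-1-en-3-yne | C=CC#C | starting material
3 | lithium but-1-en-3-yn-1-ide | [Li]C#CC=C | intermediate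
4 | (2S)-2-hydroxyhept-6-en-4-yn-3-one | C[C@H](O)C(=O)C#CC=C | intermediate
5 | vinylmagnesium bromide | C=C[Mg]Br | starting material
6 | (2S,3R)-3-ethenylhept-6-en-4-yne-2,3-diol | C[C@H](O)[C@@](O)(C=C)C#CC=C | intermediate
7 | (3R)-3-ethenyl-3-hydroxyhept-6-en-4-yn-2-one | CC(=O)[C@@](O)(C=C)C#CC=C | intermediate
8 | (S)-5-(hydroxymethyl)furan-2(5H)-one | OC[C@H]1OC(=O)C=C1 | starting material
9 | (5S)-5-[(triethylsilyloxy)methyl]furan-2(5H)-one | CC[Si](CC)(CC)OC[C@H]1OC(=O)C=C1 | intermediate
10 | N,N-dimethylmethyleneiminium iodide | C[N+](C)=C.[I-] | starting material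
11 | (4S,5S)-4-ethenyl-5-[(triethylsilyloxy)methyl]-2-(trimethylsilyloxy)-4,5-dihydrofuran | CC[Si](CC)(CC)OC[C@H]1OC(O[Si](C)(C)C)=C[C@@H]1C=C | intermediate
12 | (3R,4S,5S)-3-[(dimethylamino)methyl]-4-ethenyl-5-[(triethylsilyloxy)methyl]oxolan-2-one | CC[Si](CC)(CC)OC[C@H]1OC(=O)[C@@H](CN(C)C)[C@@H]1C=C | intermediate
13 | (3R,4S,5S)-3-[(dimethylamino)methyl]-4-ethenyl-5-(hydroxymethyl)oxolan-2-one | OC[C@H]1OC(=O)[C@@H](CN(C)C)[C@@H]1C=C | intermediate
14 | trimethylammonium iodide of 13 | OC[C@H]1OC(=O)[C@@H](C[N+](C)(C)C)[C@@H]1C=C.[I-] | intermediate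
15 | (4S,5S)-4-ethenyl-5-(hydroxymethyl)-3-methylideneoxolan-2-one | OC[C@H]1OC(=O)C(=C)[C@@H]1C=C | intermediate
16 | (3R,6S,7R)-7-ethenyl-6-(hydroxymethyl)-1,5-dioxaspiro[2.4]heptan-4-one | OC[C@H]1OC(=O)[C@]2(CO2)[C@@H]1C=C | intermediate
17 | anti-homopropargylic alcohol (C-1 R, C-4 S, C-5 S; free 5-OH) | CC(=O)[C@@](O)(C=C)C#C[C@H](C)[C@H](O)[C@H]1OC(=O)[C@]2(CO2)[C@@H]1C=C | intermediate
18 | 5-O-TES ether of 17 | CC(=O)[C@@](O)(C=C)C#C[C@H](C)[C@H](O[Si](CC)(CC)CC)[C@H]1OC(=O)[C@]2(CO2)[C@@H]1C=C | intermediate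
19 | divinyl furanone (C-10 S, C-4 R) | C[C@@H](C1=CC(=O)[C@@](C)(O1)C=C)[C@H](O[Si](CC)(CC)CC)[C@H]1OC(=O)[C@]2(CO2)[C@@H]1C=C | intermediate
20 | bridged (8Z)-cycloalkene | C[C@H]1C2=CC(=O)[C@@](C)(O2)/C=C\[C@@H]3[C@H](OC(=O)[C@]3(O4)C4)[C@H]1O[Si](CC)(CC)CC | intermediate
21 | 8β,9β-diol | O[C@H]1[C@@H]2[C@H](OC(=O)[C@]2(O3)C3)[C@@H](O[Si](CC)(CC)CC)[C@@H](C)C2=CC(=O)[C@@](C)(O2)[C@H]1O | intermediate
22 | angelic acid, (Z)-2-methylbut-2-enoic acid | C/C=C(/C)C(=O)O | starting material
23 | angelic 2,4,6-trichlorobenzoic anhydride | C/C=C(/C)C(=O)OC(=O)c1c(Cl)cc(Cl)cc1Cl | intermediate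
24 | 8-O-angelate, 11,13-epoxide, 5-OTES | C/C=C(/C)C(=O)O[C@H]1[C@@H]2[C@H](OC(=O)[C@]2(O3)C3)[C@@H](O[Si](CC)(CC)CC)[C@@H](C)C2=CC(=O)[C@@](C)(O2)[C@H]1O | intermediate
25 | CNP0340393.2 (4R,5S,6S,7S,8S,9S,10S,11S) | C/C=C(/C)C(=O)O[C@H]1[C@@H]2[C@H](OC(=O)[C@]2(O)CCl)[C@@H](O)[C@@H](C)C2=CC(=O)[C@@](C)(O2)[C@H]1O | target

## Step count and weak points
Total steps: 14. Longest linear sequence: 11 (steps 4–14). The west branch (steps 1–3) joins at step 8.

**Step 10 (new reaction).**
- Risks: Meyer–Schuster isomerisation, 1,4-enyne cycloisomerisation, or a sluggish vinyl shift.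
- The fallback sets out from 18 and comes back at 19, using two known reaction types instead of π-acid catalysis.
- 18 is treated with catalytic KOt-Bu and 18-crown-6 in THF at −40 °C (anionic acyloin/α-ketol rearrangement).
- In the non-chelated alkoxide the C–O⁻ and C=O dipoles are opposed. This places the vinyl group over the same face of C-10 as in step 10, and conjugation of the new ketone with the alkyne drives the equilibrium.
- The product is the α′-hydroxy ynone F1. It is closed by the established amine-mediated cyclisation of α′-hydroxy ynones (Et2NH, EtOH, then AcOH) to give 19.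

**Step 11 (metathesis between two hindered vinyl groups in a strained ring).**
- The fallback sets out from 19 and comes back at 21, skipping 20.
- Ozonolysis of both vinyl groups (O3, CH2Cl2, −78 °C, Sudan red end-point; Me2S) gives the dialdehyde F2.
- F2 is cyclised by an intramolecular pinacol coupling with the divalent vanadium reagent made from VCl3(THF)3 and Zn in CH2Cl2.
- The chelated cis-diolate delivers the ring-cis 8,9-diol 21 directly.

**Step 8 (catalytic union of two dense fragments).**
- Risks: possible ketone reduction, and a weak Felkin preference for the 5-epimer that the catalyst must override.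
- The fallback sets out from 16 and 1 and comes back at 17, replacing hydrogen-transfer catalysis by a stoichiometric chiral allenylmetal reagent.
- 16 is oxidised with Dess–Martin periodinane to the aldehyde F3.
- Purchased (R)-but-3-yn-2-ol is converted (TBSCl, imidazole) into the silyl ether F4.
- F4 is lithiated and acylated with 1 to the ynone F5.
- F5 is vinylated with 5 under chelation control to the diol F6.
- F6 is oxidised with IBX to the ketol F7.
- F7 is desilylated with HF·pyridine to the propargylic alcohol F8.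
- F8 is mesylated (MsCl, Et3N) to the mesylate F9.
- Pd(dppf)Cl2 (5 mol %) and InI in THF–HMPA turn F9 into an allenylindium reagent: anti SN2′ attack of zerovalent palladium, then transmetalation to trivalent indium.
- This reagent adds to F3 through a cyclic SE2′ transition state and gives the anti adduct 17 under reagent control.

## Further compounds
F1 | step 10 | α′-hydroxy ynone (C-10 S) | C=C[C@](C)(O)C(=O)C#C[C@H](C)[C@H](O[Si](CC)(CC)CC)[C@H]1OC(=O)[C@]2(CO2)[C@@H]1C=C
F2 | step 11 | C-8/C-9 dialdehyde | C[C@@H](C1=CC(=O)[C@@](C)(O1)C=O)[C@H](O[Si](CC)(CC)CC)[C@H]1OC(=O)[C@]2(CO2)[C@@H]1C=O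
F3 | step 8 | (3R,6S,7R)-7-ethenyl-4-oxo-1,5-dioxaspiro[2.4]heptane-6-carbaldehyde | O=C[C@H]1OC(=O)[C@]2(CO2)[C@@H]1C=C
F4 | step 8 | (R)-3-(tert-butyldimethylsilyloxy)but-1-yne | C[C@@H](O[Si](C)(C)C(C)(C)C)C#C
F5 | step 8 | (2S,6R)-6-(tert-butyldimethylsilyloxy)-2-hydroxyhept-4-yn-3-one | C[C@H](O)C(=O)C#C[C@@H](C)O[Si](C)(C)C(C)(C)C
F6 | step 8 | (2S,3R,6R)-6-(tert-butyldimethylsilyloxy)-3-ethenylhept-4-yne-2,3-diol | C[C@H](O)[C@@](O)(C=C)C#C[C@@H](C)O[Si](C)(C)C(C)(C)C
F7 | step 8 | (3R,6R)-6-(tert-butyldimethylsilyloxy)-3-ethenyl-3-hydroxyhept-4-yn-2-one | CC(=O)[C@@](O)(C=C)C#C[C@@H](C)O[Si](C)(C)C(C)(C)C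
F8 | step 8 | (3R,6R)-3-ethenyl-3,6-dihydroxyhept-4-yn-2-one | CC(=O)[C@@](O)(C=C)C#C[C@@H](C)O
F9 | step 8 | (2R,5R)-5-ethenyl-5-hydroxy-6-oxohept-3-yn-2-yl methanesulfonate | CC(=O)[C@@](O)(C=C)C#C[C@@H](C)OS(C)(=O)=O
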